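**Plan**
- Retrosynthesis cuts the two aryl ester C–O bonds, first ring C acyl–O(B4), then ring B acyl–O(A4). In ring A it then cuts the A1–A2 and A5–A6 bonds, leading back to a cyclohexadiene and a but-2-ynoate.
- Enabling feature: ring A carries OMe at C2, an acylated oxygen at C4, the C3 methyl between them and H at C5. The methyl enol ether of 2-methylcyclohexane-1,3-dione already holds these two oxygens in differentiated form with the methyl between them. C6–Me and C1–CO2R come from the ynoate.
- Forward: ring A arene 8 arises by cycloaddition and ethylene extrusion. Part of 8 is converted into the ring B acid (C5 formylation, reduction to methyl, silylation). Ring C is made from 2,5-dimethylresorcinol.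
- The chain is joined A + B, then AB + C, and one hydrogenolysis removes all benzyl groups.
- Stereochemistry: the target is achiral. The only stereocentres on the route are the two bridgeheads of the transient racemic cycloadduct, and aromatisation erases them.

Key step: step 4

Remark: in every ring the locants are counted from the carbon bearing the carboxyl-derived carbon (C1). Compound 8 is used twice, as the ring A nucleophile and as the precursor of ring B.

**Step 1**
Reactants: 1 2-methylcyclohexane-1,3-dione
Product: 2 3-methoxy-2-methylcyclohex-2-en-1-one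
Conditions: HC(OMe)3, MeOH, cat. TsOH·H2O, rt → reflux
Reagents that add atoms: trimethyl orthoformate, COC(OC)OC (methoxy donor, exchanging with the solvent methanol, CO)
Why: Acid-catalysed vinylogous esterification of the enolised symmetric 1,3-dione gives a single enol ether, with the orthoformate removing the water formed.

**Step 2**
Reactants: 2 3-methoxy-2-methylcyclohex-2-en-1-one
Product: 3 1-methoxy-2-methyl-3-(trimethylsilyloxy)cyclohexa-1,3-diene
Conditions: LiN(iPr)2, THF, −78 °C; Me3SiCl, −78 °C → rt; pentane, filtration, bulb-to-bulb distillation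
Reagents that add atoms: chlorotrimethylsilane, C[Si](C)(C)Cl
Why: Kinetic deprotonation of the vinylogous ester takes place at the alpha-prime CH2 next to the carbonyl (Stork–Danheiser-type kinetic enolate), and O-silylation traps it as the 1-methoxy-3-silyloxy-1,3-diene.

**Step 3**
Reactants: 4 but-2-ynoic acid
Product: 5 benzyl but-2-ynoate
Conditions: BnBr, K2CO3, DMF, rt
Reagents that add atoms: benzyl bromide, BrCc1ccccc1
Why: SN2 O-alkylation of the carboxylate by benzyl bromide under mild carbonate conditions should leave the alkyne un-isomerised.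

**Step 4**
Reactants: 3 1-methoxy-2-methyl-3-(trimethylsilyloxy)cyclohexa-1,3-diene (1.5 equiv); 5 benzyl but-2-ynoate
Product: 8 benzyl 4-hydroxy-2-methoxy-3,6-dimethylbenzoate, via bicyclo[2.2.2]octadiene cycloadduct 6 (not isolated), via aryl trimethylsilyl ether 7 (not isolated)
Conditions: neat under argon, sealed tube, 110 → 170 °C; then 1 M HCl, THF, rt
Reagents that add atoms: none
Why: A thermal normal-electron-demand [4+2] cycloaddition of the electron-rich diene 3 to ynoate 5 forms the A1–A2 and A5–A6 bonds and gives the bicyclo[2.2.2]octa-2,5-diene 6, which at the same temperature loses its ethano bridge as ethylene by retro-[4+2] (Alder–Rickert cleavage) to give aryl silyl ether 7; dilute acid then frees the C4 phenol while the C2 oxygen stays a methyl ether. The closest known reaction type is the Alder–Rickert synthesis of resorcinol monoethers and orsellinate-type benzoates from 1-alkoxy-3-silyloxycyclohexa-1,3-dienes and alkynoates. Ring A is closed by the intermolecular, concerted Diels–Alder addition and becomes aromatic through the cycloreversion, which is driven by aromatisation and loss of a gas. No stereocentre remains, since the two bridgehead centres of racemic 6 vanish on aromatisation. The step needs regioselectivity only, and the diene supplies it: its largest HOMO coefficient lies at the unsubstituted terminus (alpha-carbon of the silyl enol ether, vinylogous to OMe), which bonds to the methyl-bearing beta-carbon of 5, so that OMe ends ortho and the silyloxy group para to the ester.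

**Step 5**
Reactants: 8 benzyl 4-hydroxy-2-methoxy-3,6-dimethylbenzoate
Product: 9 benzyl 5-formyl-4-hydroxy-2-methoxy-3,6-dimethylbenzoate
Conditions: MgCl2 (anhydrous), Et3N, (CH2O)n, MeCN, reflux; 1 M HCl work-up
Reagents that add atoms: paraformaldehyde (formaldehyde), C=O
Why: In this magnesium-phenoxide-directed ortho-formylation (Casnati–Skattebøl) the chloromagnesium phenoxide delivers formaldehyde to C5, the only free ortho position, and a second formaldehyde oxidises the hydroxymethyl intermediate by hydride transfer.

**Step 6**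
Reactants: 9 benzyl 5-formyl-4-hydroxy-2-methoxy-3,6-dimethylbenzoate
Product: 10 4-hydroxy-2-methoxy-3,5,6-trimethylbenzoic acid
Conditions: H2 (1–3 atm), 10% Pd/C, AcOH–EtOAc (cat. HCl), rt
Reagents that add atoms: none
Why: Catalytic hydrogenolysis should cleave the benzyl ester and, under the acidic conditions, reduce the ortho-hydroxy aldehyde through its benzylic alcohol (activated by the ortho OH and para OMe) to the C5 methyl group.

**Step 7**
Reactants: 10 4-hydroxy-2-methoxy-3,5,6-trimethylbenzoic acid
Product: 12 4-(tert-butyldimethylsilyloxy)-2-methoxy-3,5,6-trimethylbenzoic acid, via bis-silylated ester 11 (not isolated)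
Conditions: TBSCl (2.5 equiv), imidazole, DMF, rt → 40 °C; then AcOH–THF–H2O, rt
Reagents that add atoms: tert-butyldimethylsilyl chloride, CC(C)(C)[Si](C)(C)Cl
Why: Imidazole-promoted silylation caps both the phenol and the acid, and mild aqueous acid then solvolyses only the far more labile silyl ester, leaving the hindered aryl silyl ether.

**Step 8**
Reactants: 12 4-(tert-butyldimethylsilyloxy)-2-methoxy-3,5,6-trimethylbenzoic acid; 8 benzyl 4-hydroxy-2-methoxy-3,6-dimethylbenzoate
Product: 13 benzyl 4-{[4-(tert-butyldimethylsilyloxy)-2-methoxy-3,5,6-trimethylbenzoyl]oxy}-2-methoxy-3,6-dimethylbenzoate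
Conditions: (CF3CO)2O, toluene, 0 °C → rt (12 and the anhydride premixed, then 8)
Reagents that add atoms: none
Why: Trifluoroacetic-anhydride-mediated esterification suits doubly ortho-substituted, electron-rich benzoic acids, whose mixed anhydride ionises readily to a small linear acylium ion that the phenol oxygen of 8 captures.

**Step 9**
Reactants: 13 benzyl 4-{[4-(tert-butyldimethylsilyloxy)-2-methoxy-3,5,6-trimethylbenzoyl]oxy}-2-methoxy-3,6-dimethylbenzoate
Product: 14 benzyl 4-[(4-hydroxy-2-methoxy-3,5,6-trimethylbenzoyl)oxy]-2-methoxy-3,6-dimethylbenzoate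
Conditions: Bu4NF, AcOH, THF, 0 °C
Reagents that add atoms: none
Why: Fluoride cleaves the aryl silyl ether through the strong Si–F bond, and the acetic acid buffer protonates the phenoxide at once so that the hindered aryl ester and the benzyl ester are not attacked.

**Step 10**
Reactants: 15 2,5-dimethylresorcinol
Product: 16 2,4-dihydroxy-3,6-dimethylbenzaldehyde
Conditions: POCl3, DMF, 0 °C → rt; then H2O, 50 °C
Reagents that add atoms: N,N-dimethylformamide, CN(C)C=O; water, O
Why: In this Vilsmeier–Haack formylation the chloroiminium ion attacks one of the two symmetry-equivalent positions ortho and para to the hydroxyl groups, and the new formyl group deactivates the ring towards a second attack.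

**Step 11**
Reactants: 16 2,4-dihydroxy-3,6-dimethylbenzaldehyde
Product: 17 2,4-bis(benzyloxy)-3,6-dimethylbenzaldehyde
Conditions: BnBr (2.5 equiv), K2CO3, DMF, 60 °C
Reagents that add atoms: benzyl bromide, BrCc1ccccc1
Why: Williamson etherification of both phenols, with warming so that the hydrogen-bonded 2-OH is alkylated as well.

**Step 12**
Reactants: 17 2,4-bis(benzyloxy)-3,6-dimethylbenzaldehyde
Product: 18 2,4-bis(benzyloxy)-3,6-dimethylbenzoic acid
Conditions: NaClO2, NaH2PO4, 2-methylbut-2-ene, t-BuOH–THF–H2O, rt
Reagents that add atoms: sodium chlorite, [Na+].[O-]Cl=O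
Why: Pinnick oxidation converts the hindered aryl aldehyde to the acid without touching the benzyl ethers, the alkene trapping hypochlorous acid before it can chlorinate the electron-rich ring.

**Step 13**
Reactants: 14 benzyl 4-[(4-hydroxy-2-methoxy-3,5,6-trimethylbenzoyl)oxy]-2-methoxy-3,6-dimethylbenzoate; 18 2,4-bis(benzyloxy)-3,6-dimethylbenzoic acid (1.5 equiv)
Product: 19 benzyl 4-[(4-{[2,4-bis(benzyloxy)-3,6-dimethylbenzoyl]oxy}-2-methoxy-3,5,6-trimethylbenzoyl)oxy]-2-methoxy-3,6-dimethylbenzoate
Conditions: (CF3CO)2O, toluene, rt → 40 °C (18 and the anhydride premixed, then 14)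
Reagents that add atoms: none
Why: The same trifluoroacetic-anhydride esterification is used because its acylium-type acyl donor is small enough to reach the phenol flanked by two methyl groups, while the existing hindered aryl ester and the benzyl groups should be inert at this temperature.

**Step 14**
Reactants: 19 benzyl 4-[(4-{[2,4-bis(benzyloxy)-3,6-dimethylbenzoyl]oxy}-2-methoxy-3,5,6-trimethylbenzoyl)oxy]-2-methoxy-3,6-dimethylbenzoate
Product: 20 4-[(4-{[2,4-dihydroxy-3,6-dimethylbenzoyl]oxy}-2-methoxy-3,5,6-trimethylbenzoyl)oxy]-2-methoxy-3,6-dimethylbenzoic acid (target CNP0425440.0)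
Conditions: H2 (1 atm), 10% Pd/C, EtOAc–THF, rt
Reagents that add atoms: none
Why: Neutral hydrogenolysis over palladium on carbon removes the two benzyl ethers and the benzyl ester in one operation and leaves the aryl ester links and methyl ethers intact.

**Compound list**
1 | 2-methylcyclohexane-1,3-dione | CC1C(=O)CCCC1=O | starting material
2 | 3-methoxy-2-methylcyclohex-2-en-1-one | COC1=C(C)C(=O)CCC1 | intermediate
3 | 1-methoxy-2-methyl-3-(trimethylsilyloxy)cyclohexa-1,3-diene | COC1=C(C)C(O[Si](C)(C)C)=CCC1 | intermediate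
4 | but-2-ynoic acid | CC#CC(=O)O | starting material
5 | benzyl but-2-ynoate | CC#CC(=O)OCc1ccccc1 | intermediate
6 | benzyl 1-methoxy-3,6-dimethyl-5-(trimethylsilyloxy)bicyclo[2.2.2]octa-2,5-diene-2-carboxylate (racemic, transient) | COC12CCC(C(C)=C1C(=O)OCc3ccccc3)C(O[Si](C)(C)C)=C2C | intermediate
7 | benzyl 2-methoxy-3,6-dimethyl-4-(trimethylsilyloxy)benzoate | COc1c(C)c(O[Si](C)(C)C)cc(C)c1C(=O)OCc1ccccc1 | intermediate
8 | benzyl 4-hydroxy-2-methoxy-3,6-dimethylbenzoate | COc1c(C)c(O)cc(C)c1C(=O)OCc1ccccc1 | intermediate
9 | benzyl 5-formyl-4-hydroxy-2-methoxy-3,6-dimethylbenzoate | COc1c(C)c(O)c(C=O)c(C)c1C(=O)OCc1ccccc1 | intermediate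
10 | 4-hydroxy-2-methoxy-3,5,6-trimethylbenzoic acid | COc1c(C)c(O)c(C)c(C)c1C(=O)O | intermediate
11 | tert-butyldimethylsilyl 4-(tert-butyldimethylsilyloxy)-2-methoxy-3,5,6-trimethylbenzoate | COc1c(C)c(O[Si](C)(C)C(C)(C)C)c(C)c(C)c1C(=O)O[Si](C)(C)C(C)(C)C | intermediate
12 | 4-(tert-butyldimethylsilyloxy)-2-methoxy-3,5,6-trimethylbenzoic acid | COc1c(C)c(O[Si](C)(C)C(C)(C)C)c(C)c(C)c1C(=O)O | intermediate
13 | benzyl 4-{[4-(tert-butyldimethylsilyloxy)-2-methoxy-3,5,6-trimethylbenzoyl]oxy}-2-methoxy-3,6-dimethylbenzoate | COc1c(C)c(OC(=O)c2c(C)c(C)c(O[Si](C)(C)C(C)(C)C)c(C)c2OC)cc(C)c1C(=O)OCc1ccccc1 | intermediate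
14 | benzyl 4-[(4-hydroxy-2-methoxy-3,5,6-trimethylbenzoyl)oxy]-2-methoxy-3,6-dimethylbenzoate | COc1c(C)c(OC(=O)c2c(C)c(C)c(O)c(C)c2OC)cc(C)c1C(=O)OCc1ccccc1 | intermediate
15 | 2,5-dimethylresorcinol (2,5-dimethylbenzene-1,3-diol) | Cc1cc(O)c(C)c(O)c1 | starting material
16 | 2,4-dihydroxy-3,6-dimethylbenzaldehyde | Cc1cc(O)c(C)c(O)c1C=O | intermediate
17 | 2,4-bis(benzyloxy)-3,6-dimethylbenzaldehyde | Cc1cc(OCc2ccccc2)c(C)c(OCc2ccccc2)c1C=O | intermediate
18 | 2,4-bis(benzyloxy)-3,6-dimethylbenzoic acid | Cc1cc(OCc2ccccc2)c(C)c(OCc2ccccc2)c1C(=O)O | intermediate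
19 | benzyl 4-[(4-{[2,4-bis(benzyloxy)-3,6-dimethylbenzoyl]oxy}-2-methoxy-3,5,6-trimethylbenzoyl)oxy]-2-methoxy-3,6-dimethylbenzoate | COc1c(C)c(OC(=O)c2c(C)c(C)c(OC(=O)c3c(C)cc(OCc4ccccc4)c(C)c3OCc5ccccc5)c(C)c2OC)cc(C)c1C(=O)OCc6ccccc6 | intermediate
20 | 4-[(4-{[2,4-dihydroxy-3,6-dimethylbenzoyl]oxy}-2-methoxy-3,5,6-trimethylbenzoyl)oxy]-2-methoxy-3,6-dimethylbenzoic acid | COc1c(C)c(OC(=O)c2c(C)c(C)c(OC(=O)c3c(C)cc(O)c(C)c3O)c(C)c2OC)cc(C)c1C(=O)O | target

**Step count**
Total: 14 steps.
Longest linear sequence: 10 steps (steps 1, 2, 4, 5, 6, 7, 8, 9, 13, 14, from dione 1).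

**Steps most likely to fail**

1. Step 4. The cycloaddition of the weakly activated, beta-methylated ynoate may be slower than thermal decay of the silyl dienol ether (desilylation back to 2, hydrogen shifts, oligomerisation). The fallback keeps the same two ring bonds but uses a stronger dienophile. It sets out from 3 and commercial but-2-ynal (CC#CC=O), which should add in toluene at 80–110 °C to give 1-methoxy-3,6-dimethyl-5-(trimethylsilyloxy)bicyclo[2.2.2]octa-2,5-diene-2-carbaldehyde F1. Further heating to about 140 °C should expel ethylene to give 2-methoxy-3,6-dimethyl-4-(trimethylsilyloxy)benzaldehyde F2, and dilute HCl in THF frees 4-hydroxy-2-methoxy-3,6-dimethylbenzaldehyde F3. Chlorite oxidation with sulfamic acid as scavenger (NaClO2, H2NSO3H, aqueous dioxane) gives 4-hydroxy-2-methoxy-3,6-dimethylbenzoic acid F4. Selective carboxylate alkylation (BnBr, KHCO3, DMF, rt) returns to the route at 8.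

2. Step 13. O-acylation of the doubly ortho-methylated, ester-deactivated phenol by a doubly ortho-substituted acyl donor may be too slow, so that trifluoroacetylation of the phenol or acid-induced loss of the ortho benzyl ether takes over. The fallback switches from acidic acylium transfer to an anionic nucleophile and an acyl chloride. It sets out from 18, which with (COCl)2 and cat. DMF in CH2Cl2 gives 2,4-bis(benzyloxy)-3,6-dimethylbenzoyl chloride F5. Separately, 14 is deprotonated with NaH in THF at 0 °C to the sodium phenoxide of 14 F6. Combining the two (THF, 0 °C → 50 °C) returns to the route at 19.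

3. Step 6. The reduction of the hindered, hydrogen-bonded aldehyde may stall at the benzylic alcohol while the benzyl ester is already cleaved, giving mixtures. The fallback separates the two events and reduces the aldehyde by ionic hydrogenation. It sets out from 9, which with Et3SiH and CF3CO2H in CH2Cl2 (0 °C → rt) should give benzyl 4-hydroxy-2-methoxy-3,5,6-trimethylbenzoate F7. Neutral hydrogenolysis (H2, 10% Pd/C, EtOAc) then returns to the route at 10.

**Further compounds**
F1 | step 4 | 1-methoxy-3,6-dimethyl-5-(trimethylsilyloxy)bicyclo[2.2.2]octa-2,5-diene-2-carbaldehyde | COC12CCC(C(C)=C1C=O)C(O[Si](C)(C)C)=C2C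
F2 | step 4 | 2-methoxy-3,6-dimethyl-4-(trimethylsilyloxy)benzaldehyde | COc1c(C)c(O[Si](C)(C)C)cc(C)c1C=O
F3 | step 4 | 4-hydroxy-2-methoxy-3,6-dimethylbenzaldehyde | COc1c(C)c(O)cc(C)c1C=O
F4 | step 4 | 4-hydroxy-2-methoxy-3,6-dimethylbenzoic acid | COc1c(C)c(O)cc(C)c1C(=O)O
F5 | step 13 | 2,4-bis(benzyloxy)-3,6-dimethylbenzoyl chloride | Cc1cc(OCc2ccccc2)c(C)c(OCc2ccccc2)c1C(Cl)=O
F6 | step 13 | sodium phenoxide of 14 | COc1c(C)c(OC(=O)c2c(C)c(C)c([O-])c(C)c2OC)cc(C)c1C(=O)OCc1ccccc1.[Na+]
F7 | step 6 | benzyl 4-hydroxy-2-methoxy-3,5,6-trimethylbenzoate | COc1c(C)c(O)c(C)c(C)c1C(=O)OCc1ccccc1
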